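**Plan**
- Retrosynthesis: C2–C3 and C4–C4a of ring C are cut together, which removes C3–C4 as a ketene equivalent (ethoxyacetylene) and leaves an O-aryl oxocarbenium ion; O1–C2 is then cut to 3,5-bis(benzyloxy)phenol (ring A) and a ring-B benzaldehyde; the aldehyde carbon goes back to an aryl bromide; C7''–C8'' is cut by an aldol disconnection.
- Forward: the side chain is built on ring B (syn-aldol, reductive auxiliary removal, inversion at C7''), Br is exchanged for CHO, ring A is joined through O1 as an aryloxy(pivaloyloxy)methine, ring C is closed last by a cationic [4+2] event, then silyl and benzyl groups are removed.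
- Enabling feature: O1 links the benzylic C2 (stabilised by ring B) to ring A, whose ortho carbon C4a is activated by O5 and O7; after ionisation, C4a=C8a–O1=C2 is a cationic 2-oxadiene that takes up a two-carbon partner at C2 and C4a.
- Stereochemistry: C8'' from the oxazolidinone auxiliary (syn-aldol); C7'' by SN2 inversion of the syn-derived alcohol (threo to erythro); C2 from a chiral counter-anion in a stereoconvergent step in which both acetal epimers pass through one planar cation.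

Key step: step 10

Assumption: step 10 is written for the enantiomer of the acid that delivers the 2S configuration.

**Route**

Step 1
Reactants: 1 4-bromo-2,6-dimethoxyphenol
Product: 2 2-(4-bromo-2,6-dimethoxyphenoxy)acetic acid
Conditions: ClCH2CO2H, NaOH, H2O, reflux; then HCl
Reagents that add atoms: chloroacetic acid, OC(=O)CCl
Why: Williamson ether synthesis, in which the phenoxide displaces chloride from the unhindered primary carbon of chloroacetate.

Step 2
Reactants: 2 2-(4-bromo-2,6-dimethoxyphenoxy)acetic acid; 3 (R)-4-benzyl-1,3-oxazolidin-2-one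
Product: 5 (R)-4-benzyl-3-[2-(4-bromo-2,6-dimethoxyphenoxy)acetyl]-1,3-oxazolidin-2-one, via mixed pivalic anhydride 4 (not isolated)
Conditions: PivCl, Et3N, THF, −20 °C; then 3, LiCl, −20 °C → rt
Reagents that add atoms: none
Why: N-acylation of the oxazolidinone through a mixed anhydride, the nucleophile attacking the less hindered aryloxyacetyl carbonyl.

Step 3
Reactants: 5 (R)-4-benzyl-3-[2-(4-bromo-2,6-dimethoxyphenoxy)acetyl]-1,3-oxazolidin-2-one; 6 4-(benzyloxy)-3-methoxybenzaldehyde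
Product: 8 (R)-4-benzyl-3-[(2R,3S)-3-[4-(benzyloxy)-3-methoxyphenyl]-2-(4-bromo-2,6-dimethoxyphenoxy)-3-hydroxypropanoyl]-1,3-oxazolidin-2-one, via dibutylboron Z-enolate 7 (not isolated)
Conditions: Bu2BOTf, i-Pr2NEt, CH2Cl2, 0 °C; 6, −78 → 0 °C; then pH 7 buffer, MeOH, H2O2
Reagents that add atoms: none
Why: Evans syn-aldol reaction, in which the Z-boron enolate reacts through a Zimmerman–Traxler chair on the enolate face away from the auxiliary benzyl group, which should set the 2R,3S (syn) pair.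

Step 4
Reactants: 8 the syn-aldol adduct
Product: 9 (1S,2S)-1-[4-(benzyloxy)-3-methoxyphenyl]-2-(4-bromo-2,6-dimethoxyphenoxy)propane-1,3-diol (threo)
Conditions: LiBH4, H2O (1 equiv), Et2O–THF, 0 °C
Reagents that add atoms: none
Why: reductive cleavage of the N-acyl oxazolidinone with LiBH4 should give the primary alcohol and return the auxiliary without touching either stereocentre.

Step 5
Reactants: 9 the threo diol
Product: 10 (1S,2S)-1-[4-(benzyloxy)-3-methoxyphenyl]-2-(4-bromo-2,6-dimethoxyphenoxy)-3-[(triisopropylsilyl)oxy]propan-1-ol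
Conditions: TIPSCl, imidazole, DMF, 0 °C → rt
Reagents that add atoms: triisopropylsilyl chloride, CC(C)[Si](Cl)(C(C)C)C(C)C
Why: chemoselective silylation, the bulky silyl chloride reacting at the primary hydroxyl far faster than at the hindered secondary benzylic one.

Step 6
Reactants: 10 the threo mono-silyl ether
Product: 12 (1R,2S)-1-[4-(benzyloxy)-3-methoxyphenyl]-2-(4-bromo-2,6-dimethoxyphenoxy)-3-[(triisopropylsilyl)oxy]propan-1-ol (erythro), via inverted 4-nitrobenzoate 11 (not isolated)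
Conditions: PPh3, DIAD, 4-nitrobenzoic acid, THF, 0 °C → rt; then K2CO3, MeOH, rt
Reagents that add atoms: 4-nitrobenzoic acid, OC(=O)c1ccc(cc1)[N+](=O)[O-]
Why: Mitsunobu inversion, the carboxylate displacing the oxyphosphonium group at C1 by SN2 (the neighbouring aryloxy group disfavours ionisation), after which methanolysis at the acyl carbon frees the inverted alcohol.

Step 7
Reactants: 12 the erythro mono-silyl ether
Product: 13 tert-butyl{(1R,2S)-1-[4-(benzyloxy)-3-methoxyphenyl]-2-(4-bromo-2,6-dimethoxyphenoxy)-3-[(triisopropylsilyl)oxy]propoxy}dimethylsilane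
Conditions: TBSOTf, 2,6-lutidine, CH2Cl2, 0 °C
Reagents that add atoms: tert-butyldimethylsilyl triflate, CC(C)(C)[Si](C)(C)OS(=O)(=O)C(F)(F)F
Why: silylation of a hindered secondary alcohol with a silyl triflate and a hindered base, which removes the last acidic proton before the organolithium step.

Step 8
Reactants: 13 the bis-silyl aryl bromide
Product: 15 4-({(1R,2S)-1-[4-(benzyloxy)-3-methoxyphenyl]-1-[(tert-butyldimethylsilyl)oxy]-3-[(triisopropylsilyl)oxy]propan-2-yl}oxy)-3,5-dimethoxybenzaldehyde, via aryllithium 14 (not isolated)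
Conditions: n-BuLi, THF, −78 °C; DMF, −78 → 0 °C; aq. NH4Cl
Reagents that add atoms: N,N-dimethylformamide, CN(C)C=O
Why: bromine–lithium exchange followed by formylation with DMF (Bouveault aldehyde synthesis), the exchange at −78 °C being faster than any deprotonation of the ethers.

Step 9
Reactants: 15 the ring-B aldehyde; 16 3,5-bis(benzyloxy)phenol
Product: 18 [3,5-bis(benzyloxy)phenoxy][4-({(1R,2S)-1-[4-(benzyloxy)-3-methoxyphenyl]-1-[(tert-butyldimethylsilyl)oxy]-3-[(triisopropylsilyl)oxy]propan-2-yl}oxy)-3,5-dimethoxyphenyl]methyl pivalate (both epimers at the acetal carbon), via α-chlorobenzyl pivalate 17 (not isolated)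
Conditions: PivCl, ZnCl2 (2 mol%), CH2Cl2, 0 °C → rt; then sodium salt of 16 (from NaH), THF–DMF, −40 → 0 °C
Reagents that add atoms: pivaloyl chloride, CC(C)(C)C(Cl)=O
Why: ZnCl2-catalysed addition of an acyl chloride across the aldehyde gives the α-chloroalkyl ester, whose chloride is displaced at oxygen by the phenoxide (acyloxyalkyl aryl ether formation); the new acetal centre forms unselectively, which is harmless because step 10 erases it.

Step 10
Reactants: 18 the aryloxy(pivaloyloxy)methine; 19 ethoxyethyne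
Product: 21 (2S)-5,7-bis(benzyloxy)-2-[4-({(1R,2S)-1-[4-(benzyloxy)-3-methoxyphenyl]-1-[(tert-butyldimethylsilyl)oxy]-3-[(triisopropylsilyl)oxy]propan-2-yl}oxy)-3,5-dimethoxyphenyl]chroman-4-one, via 4-ethoxy-2H-chromene 20 (not isolated)
Conditions: imidodiphosphorimidate acid HN[P(=NSO2CF3)(O2C20H10Ar2)]2 (Ar = 3,5-(CF3)2C6H3; 5 mol%, antipode chosen for the 2S configuration), 19 (3 equiv, added in portions), toluene, −60 °C; then aq. oxalic acid, THF, 0 °C
Reagents that add atoms: water, O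
Why: Proposed new method: the confined acid protonates the pivalate carbonyl of 18 and expels pivalic acid (the acyloxy group, not the aryloxy group, leaves), so both acetal epimers give one planar O-aryl oxocarbenium ion, the cationic 2-oxadiene C4a=C8a–O1=C2, held as a contact ion pair with the chiral anion. The terminal carbon of ethoxyethyne attacks C2 on the face left open by the anion (C2–C3 bond; 2S under catalyst control), the resulting ethoxyketenium ion is captured by C4a of ring A (C4–C4a bond), and loss of the ring proton returns the acid. The closest known reaction types are the oxa-Povarov reaction (Lewis-acid [4+2] of aryl oxocarbenium ions with alkenes to chromans), additions of alkoxyalkynes to acetal-derived oxocarbenium ions, ketenium–arene Friedel–Crafts cyclisations of ynol ethers and chiral-anion-controlled additions of π-nucleophiles to oxocarbenium ion pairs; their merger into an enantioselective [4+2] with a ketene equivalent is the new element. Ring C closes by a six-membered Friedel–Crafts attack on the sp carbon of the ketenium ion (6-exo-dig with respect to its C=O+ bond, the C3=C4 bond staying in the ring). The step needs facial selectivity at C2 (anion control, the side-chain stereocentres being remote), capture of the cation by the alkyne rather than by an electron-rich ring (alkyne in excess, dilution, low temperature), and six-membered closure onto ring A rather than five-membered closure onto ring B or ketenium oligomerisation, which the two equivalent, doubly oxygen-activated ortho carbons of ring A should secure. Mild aqueous acid then hydrolyses enol ether 20 to the ketone without affecting C2.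

Step 11
Reactants: 21 the protected flavanone
Product: 22 (2S)-5,7-bis(benzyloxy)-2-[4-({(1R,2S)-1-[4-(benzyloxy)-3-methoxyphenyl]-1,3-dihydroxypropan-2-yl}oxy)-3,5-dimethoxyphenyl]chroman-4-one
Conditions: HF·pyridine, pyridine, THF, 0 °C → rt
Reagents that add atoms: none
Why: fluoride-mediated desilylation under buffered, weakly acidic conditions should remove both silyl ethers without opening the flavanone or ionising the benzylic alcohol.

Step 12
Reactants: 22 the tribenzyl ether
Product: 23 (2S)-5,7-dihydroxy-2-[4-({(1R,2S)-1,3-dihydroxy-1-(4-hydroxy-3-methoxyphenyl)propan-2-yl}oxy)-3,5-dimethoxyphenyl]chroman-4-one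
Conditions: H2 (1 atm), Pd/C, EtOAc–MeOH, rt
Reagents that add atoms: none
Why: catalytic hydrogenolysis of the three aryl benzyl ethers under neutral conditions, which should spare the ketone, the ring-C benzylic ether and the benzylic alcohol if stopped at full conversion.

**Compound list**

1 | 4-bromo-2,6-dimethoxyphenol | COc1cc(Br)cc(OC)c1O | starting material
2 | 2-(4-bromo-2,6-dimethoxyphenoxy)acetic acid | COc1cc(Br)cc(OC)c1OCC(O)=O | intermediate
3 | (R)-4-benzyl-1,3-oxazolidin-2-one | O=C1N[C@H](Cc2ccccc2)CO1 | starting material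
4 | 2-(4-bromo-2,6-dimethoxyphenoxy)acetic pivalic anhydride | COc1cc(Br)cc(OC)c1OCC(=O)OC(=O)C(C)(C)C | intermediate
5 | (R)-4-benzyl-3-[2-(4-bromo-2,6-dimethoxyphenoxy)acetyl]-1,3-oxazolidin-2-one | COc1cc(Br)cc(OC)c1OCC(=O)N1C(=O)OC[C@H]1Cc1ccccc1 | intermediate
6 | 4-(benzyloxy)-3-methoxybenzaldehyde | COc1cc(C=O)ccc1OCc1ccccc1 | starting material
7 | dibutylboron Z-enolate of 5 | CCCCB(CCCC)O/C(=C\Oc1c(OC)cc(Br)cc1OC)N1C(=O)OC[C@H]1Cc1ccccc1 | intermediate
8 | (R)-4-benzyl-3-[(2R,3S)-3-[4-(benzyloxy)-3-methoxyphenyl]-2-(4-bromo-2,6-dimethoxyphenoxy)-3-hydroxypropanoyl]-1,3-oxazolidin-2-one | COc1cc([C@H](O)[C@H](C(=O)N2C(=O)OC[C@H]2Cc2ccccc2)Oc2c(OC)cc(Br)cc2OC)ccc1OCc1ccccc1 | intermediate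
9 | (1S,2S)-1-[4-(benzyloxy)-3-methoxyphenyl]-2-(4-bromo-2,6-dimethoxyphenoxy)propane-1,3-diol | COc1cc([C@H](O)[C@H](CO)Oc2c(OC)cc(Br)cc2OC)ccc1OCc1ccccc1 | intermediate
10 | (1S,2S)-1-[4-(benzyloxy)-3-methoxyphenyl]-2-(4-bromo-2,6-dimethoxyphenoxy)-3-[(triisopropylsilyl)oxy]propan-1-ol | COc1cc([C@H](O)[C@H](CO[Si](C(C)C)(C(C)C)C(C)C)Oc2c(OC)cc(Br)cc2OC)ccc1OCc1ccccc1 | intermediate
11 | (1R,2S)-1-[4-(benzyloxy)-3-methoxyphenyl]-2-(4-bromo-2,6-dimethoxyphenoxy)-3-[(triisopropylsilyl)oxy]propyl 4-nitrobenzoate | COc1cc([C@@H](OC(=O)c2ccc(cc2)[N+](=O)[O-])[C@H](CO[Si](C(C)C)(C(C)C)C(C)C)Oc2c(OC)cc(Br)cc2OC)ccc1OCc1ccccc1 | intermediate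
12 | (1R,2S)-1-[4-(benzyloxy)-3-methoxyphenyl]-2-(4-bromo-2,6-dimethoxyphenoxy)-3-[(triisopropylsilyl)oxy]propan-1-ol | COc1cc([C@@H](O)[C@H](CO[Si](C(C)C)(C(C)C)C(C)C)Oc2c(OC)cc(Br)cc2OC)ccc1OCc1ccccc1 | intermediate
13 | tert-butyl{(1R,2S)-1-[4-(benzyloxy)-3-methoxyphenyl]-2-(4-bromo-2,6-dimethoxyphenoxy)-3-[(triisopropylsilyl)oxy]propoxy}dimethylsilane | COc1cc([C@@H](O[Si](C)(C)C(C)(C)C)[C@H](CO[Si](C(C)C)(C(C)C)C(C)C)Oc2c(OC)cc(Br)cc2OC)ccc1OCc1ccccc1 | intermediate
14 | aryllithium from 13 (Li in place of Br) | COc1cc([C@@H](O[Si](C)(C)C(C)(C)C)[C@H](CO[Si](C(C)C)(C(C)C)C(C)C)Oc2c(OC)cc([Li])cc2OC)ccc1OCc1ccccc1 | intermediate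
15 | 4-({(1R,2S)-1-[4-(benzyloxy)-3-methoxyphenyl]-1-[(tert-butyldimethylsilyl)oxy]-3-[(triisopropylsilyl)oxy]propan-2-yl}oxy)-3,5-dimethoxybenzaldehyde | COc1cc([C@@H](O[Si](C)(C)C(C)(C)C)[C@H](CO[Si](C(C)C)(C(C)C)C(C)C)Oc2c(OC)cc(C=O)cc2OC)ccc1OCc1ccccc1 | intermediate
16 | 3,5-bis(benzyloxy)phenol | Oc1cc(OCc2ccccc2)cc(OCc2ccccc2)c1 | starting material
17 | chloro[4-({(1R,2S)-1-[4-(benzyloxy)-3-methoxyphenyl]-1-[(tert-butyldimethylsilyl)oxy]-3-[(triisopropylsilyl)oxy]propan-2-yl}oxy)-3,5-dimethoxyphenyl]methyl pivalate (both epimers) | COc1cc([C@@H](O[Si](C)(C)C(C)(C)C)[C@H](CO[Si](C(C)C)(C(C)C)C(C)C)Oc2c(OC)cc(C(Cl)OC(=O)C(C)(C)C)cc2OC)ccc1OCc1ccccc1 | intermediate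
18 | [3,5-bis(benzyloxy)phenoxy][4-({(1R,2S)-1-[4-(benzyloxy)-3-methoxyphenyl]-1-[(tert-butyldimethylsilyl)oxy]-3-[(triisopropylsilyl)oxy]propan-2-yl}oxy)-3,5-dimethoxyphenyl]methyl pivalate (both epimers) | COc1cc([C@@H](O[Si](C)(C)C(C)(C)C)[C@H](CO[Si](C(C)C)(C(C)C)C(C)C)Oc2c(OC)cc(C(OC(=O)C(C)(C)C)Oc3cc(OCc4ccccc4)cc(OCc4ccccc4)c3)cc2OC)ccc1OCc1ccccc1 | intermediate
19 | ethoxyethyne | CCOC#C | starting material
20 | (2S)-5,7-bis(benzyloxy)-4-ethoxy-2-[4-({(1R,2S)-1-[4-(benzyloxy)-3-methoxyphenyl]-1-[(tert-butyldimethylsilyl)oxy]-3-[(triisopropylsilyl)oxy]propan-2-yl}oxy)-3,5-dimethoxyphenyl]-2H-chromene | COc1cc([C@@H](O[Si](C)(C)C(C)(C)C)[C@H](CO[Si](C(C)C)(C(C)C)C(C)C)Oc2c(OC)cc([C@@H]3C=C(OCC)c4c(OCc5ccccc5)cc(OCc5ccccc5)cc4O3)cc2OC)ccc1OCc1ccccc1 | intermediate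
21 | (2S)-5,7-bis(benzyloxy)-2-[4-({(1R,2S)-1-[4-(benzyloxy)-3-methoxyphenyl]-1-[(tert-butyldimethylsilyl)oxy]-3-[(triisopropylsilyl)oxy]propan-2-yl}oxy)-3,5-dimethoxyphenyl]chroman-4-one | COc1cc([C@@H](O[Si](C)(C)C(C)(C)C)[C@H](CO[Si](C(C)C)(C(C)C)C(C)C)Oc2c(OC)cc([C@@H]3CC(=O)c4c(OCc5ccccc5)cc(OCc5ccccc5)cc4O3)cc2OC)ccc1OCc1ccccc1 | intermediate
22 | (2S)-5,7-bis(benzyloxy)-2-[4-({(1R,2S)-1-[4-(benzyloxy)-3-methoxyphenyl]-1,3-dihydroxypropan-2-yl}oxy)-3,5-dimethoxyphenyl]chroman-4-one | COc1cc([C@@H](O)[C@H](CO)Oc2c(OC)cc([C@@H]3CC(=O)c4c(OCc5ccccc5)cc(OCc5ccccc5)cc4O3)cc2OC)ccc1OCc1ccccc1 | intermediate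
23 | (2S)-5,7-dihydroxy-2-[4-({(1R,2S)-1,3-dihydroxy-1-(4-hydroxy-3-methoxyphenyl)propan-2-yl}oxy)-3,5-dimethoxyphenyl]chroman-4-one | COc1cc([C@@H](O)[C@H](CO)Oc2c(OC)cc([C@@H]3CC(=O)c4c(O)cc(O)cc4O3)cc2OC)ccc1O | target

**Step count and risks**

Total steps: 12. Longest linear sequence: 12 (1 → 23); compounds 3, 6, 16 and 19 enter as purchased materials.

Steps most likely to fail:

1. Step 10 (proposed new method). The ion pair may be too loose for good facial control at C2. The cation may be captured by an electron-rich ring of a second molecule instead of by the alkyne, and the strong acid may consume the alkyne. The fallback uses known chemistry, sets out from 13 and comes back at 21. Bromine–lithium exchange on 13 (n-BuLi, −78 °C), borylation with B(Oi-Pr)3 and mild acidic work-up should give [4-({(1R,2S)-1-[4-(benzyloxy)-3-methoxyphenyl]-1-[(tert-butyldimethylsilyl)oxy]-3-[(triisopropylsilyl)oxy]propan-2-yl}oxy)-3,5-dimethoxyphenyl]boronic acid F1. Purchasable 5,7-dihydroxy-4H-chromen-4-one is benzylated (BnBr, K2CO3, DMF) to 5,7-bis(benzyloxy)-4H-chromen-4-one F2. Enantioselective conjugate addition of F1 to F2 with Pd(OCOCF3)2 and a 4-tert-butyl-2-(pyridin-2-yl)-4,5-dihydrooxazole ligand (NH4PF6, H2O, ClCH2CH2Cl, 60 °C; the ligand enantiomer that gives 2S) should deliver 21 directly. This is the established arylboronic acid addition to chromones.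

2. Step 9. The ambident phenoxide may alkylate at ring carbon, acyl transfer from the pivalate to the phenoxide may regenerate the aldehyde, or the acyl chloride adduct of the electron-rich aldehyde may revert before capture. The fallback sets out from 15 and comes back at 21. Pinnick oxidation of 15 (NaClO2, NaH2PO4, 2-methyl-2-butene) should give 4-({(1R,2S)-1-[4-(benzyloxy)-3-methoxyphenyl]-1-[(tert-butyldimethylsilyl)oxy]-3-[(triisopropylsilyl)oxy]propan-2-yl}oxy)-3,5-dimethoxybenzoic acid F3. Carbodiimide esterification with 16 (EDC, DMAP) should give 3,5-bis(benzyloxy)phenyl 4-({(1R,2S)-1-[4-(benzyloxy)-3-methoxyphenyl]-1-[(tert-butyldimethylsilyl)oxy]-3-[(triisopropylsilyl)oxy]propan-2-yl}oxy)-3,5-dimethoxybenzoate F4. Reductive acetylation of the ester (i-Bu2AlH, −78 °C; then Ac2O, pyridine, DMAP, trapping the aluminium hemiacetal before it collapses) should give the acetate analogue of 18, [3,5-bis(benzyloxy)phenoxy][4-({(1R,2S)-1-[4-(benzyloxy)-3-methoxyphenyl]-1-[(tert-butyldimethylsilyl)oxy]-3-[(triisopropylsilyl)oxy]propan-2-yl}oxy)-3,5-dimethoxyphenyl]methyl acetate F5. F5 is taken through the conditions of step 10 in place of 18 to reach 21.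

3. Step 6. The oxyphosphonium intermediate of the electron-rich benzylic alcohol may ionise before displacement, eroding configuration at C1, or it may eliminate. The fallback sets out from 10 and comes back at 12. Dess–Martin oxidation of 10 should give (2S)-1-[4-(benzyloxy)-3-methoxyphenyl]-2-(4-bromo-2,6-dimethoxyphenoxy)-3-[(triisopropylsilyl)oxy]propan-1-one F6. Chelation-controlled reduction with Zn(BH4)2 (Et2O, −20 °C; zinc bridging the ketone and the α-aryloxy oxygen, hydride entering opposite the CH2OSi group) should give the anti (erythro) alcohol 12. The ketone must be kept cold and base-free to avoid epimerisation at C2.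

**Further compounds**

F1 | step 10 | [4-({(1R,2S)-1-[4-(benzyloxy)-3-methoxyphenyl]-1-[(tert-butyldimethylsilyl)oxy]-3-[(triisopropylsilyl)oxy]propan-2-yl}oxy)-3,5-dimethoxyphenyl]boronic acid | COc1cc([C@@H](O[Si](C)(C)C(C)(C)C)[C@H](CO[Si](C(C)C)(C(C)C)C(C)C)Oc2c(OC)cc(B(O)O)cc2OC)ccc1OCc1ccccc1
F2 | step 10 | 5,7-bis(benzyloxy)-4H-chromen-4-one | O=c1ccoc2cc(OCc3ccccc3)cc(OCc3ccccc3)c12
F3 | step 9 | 4-({(1R,2S)-1-[4-(benzyloxy)-3-methoxyphenyl]-1-[(tert-butyldimethylsilyl)oxy]-3-[(triisopropylsilyl)oxy]propan-2-yl}oxy)-3,5-dimethoxybenzoic acid | COc1cc([C@@H](O[Si](C)(C)C(C)(C)C)[C@H](CO[Si](C(C)C)(C(C)C)C(C)C)Oc2c(OC)cc(C(O)=O)cc2OC)ccc1OCc1ccccc1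
F4 | step 9 | 3,5-bis(benzyloxy)phenyl 4-({(1R,2S)-1-[4-(benzyloxy)-3-methoxyphenyl]-1-[(tert-butyldimethylsilyl)oxy]-3-[(triisopropylsilyl)oxy]propan-2-yl}oxy)-3,5-dimethoxybenzoate | COc1cc([C@@H](O[Si](C)(C)C(C)(C)C)[C@H](CO[Si](C(C)C)(C(C)C)C(C)C)Oc2c(OC)cc(C(=O)Oc3cc(OCc4ccccc4)cc(OCc4ccccc4)c3)cc2OC)ccc1OCc1ccccc1
F5 | step 9 | [3,5-bis(benzyloxy)phenoxy][4-({(1R,2S)-1-[4-(benzyloxy)-3-methoxyphenyl]-1-[(tert-butyldimethylsilyl)oxy]-3-[(triisopropylsilyl)oxy]propan-2-yl}oxy)-3,5-dimethoxyphenyl]methyl acetate (both epimers) | COc1cc([C@@H](O[Si](C)(C)C(C)(C)C)[C@H](CO[Si](C(C)C)(C(C)C)C(C)C)Oc2c(OC)cc(C(OC(C)=O)Oc3cc(OCc4ccccc4)cc(OCc4ccccc4)c3)cc2OC)ccc1OCc1ccccc1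
F6 | step 6 | (2S)-1-[4-(benzyloxy)-3-methoxyphenyl]-2-(4-bromo-2,6-dimethoxyphenoxy)-3-[(triisopropylsilyl)oxy]propan-1-one | COc1cc(C(=O)[C@H](CO[Si](C(C)C)(C(C)C)C(C)C)Oc2c(OC)cc(Br)cc2OC)ccc1OCc1ccccc1
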